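## Retrosynthetic overview

1. Rabdosiin ⇒ the same skeleton held as a 15-membered macrocyclic diester. The two lactate CO2H groups are bridged by a 2-methylidenepropane-1,3-diyl tether and the two lactate-side catechols are diacetates. One Pd(0)/amine operation releases everything.
2. Macrocycle ⇒ open, tethered bis-rosmarinate by anodic dehydrodimerisation. C8–C8′ (C2–C3 of the target) forms first and closes the temporary 15-membered ring. C6→C7′ (C8a–C1) then closes the dihydronaphthalene carbocycle.
3. Tethered substrate with only the two caffeoyl catechols free ⇒ octaacetate, by leaving-group-controlled aminolysis.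
4. Octaacetate ⇒ 2 × (R)-rosmarinic acid + 3-chloro-2-(chloromethyl)prop-1-ene + Ac2O, in one pot.
5. Both lactate stereocentres are bought in rosmarinic acid. C2 and C1 are relayed from them through the macrocycle.

Assumption: the target SMILES decodes as a trans-(1R,2S) 1-aryl-1,2-dihydronaphthalene core carrying two (R)-3-(3,4-dihydroxyphenyl)lactate esters, and commercial rosmarinic acid is the natural (R)-enantiomer.

Locants: C7/C8 are the β/α side-chain carbons of a caffeoyl arm, C9 is its ester carbonyl, Cα is the lactate stereocentre, and primes mark the second arm.

## Route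

**Step 1**
Reactants: 1, (R)-rosmarinic acid (2.05 equiv); 2, 3-chloro-2-(chloromethyl)prop-1-ene (1.0 equiv); 4, acetic anhydride
Product: 5, 2-methylidenepropane-1,3-diyl bis[(R)-rosmarinate] octaacetate, formed via the octaphenol diester 3 (not isolated); expected about 60%
Conditions: i) KHCO3 (2.2 equiv), NaI (0.2 equiv), DMF, 40 °C, 16 h, Ar; ii) Ac2O (12 equiv), pyridine (15 equiv), 0 → 23 °C, 3 h, same pot
Reagents that add atoms: 2, 3-chloro-2-(chloromethyl)prop-1-ene, C=C(CCl)CCl (C4H6 tether); 4, acetic anhydride, CC(=O)OC(C)=O (8 × acetyl)
Why: Bicarbonate ionises only the carboxylic acid (pKa about 3) and not the catechols (pKa ≥ 8.7), so a Finkelstein-assisted double SN2 carboxylate alkylation gives the bis-allylic diester and pyridine/Ac2O then acetylates all eight phenols, with neither base able to enolise Cα–H, so both (R) centres are carried through.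

**Step 2**
Reactants: 5, octaacetate
Product: 6, 2-methylidenepropane-1,3-diyl bis[(R)-3-(3,4-diacetoxyphenyl)-2-{[(E)-3-(3,4-dihydroxyphenyl)acryloyl]oxy}propanoate], with both caffeoyl catechols free and both lactate-side catechols still diacetates; expected about 60–65%, and mis-acetylated fractions are re-acetylated to 5
Conditions: morpholine (4.4 equiv), THF, −10 → 0 °C, 2–4 h (HPLC control), Ar; 0.5 M citric acid quench
Reagents that add atoms: none
Why: Aminolysis of aryl acetates by a weakly basic amine is leaving-group controlled (rate-limiting aryloxide expulsion, βlg about −1), so the acetate para to the acrylate (phenol pKa about 8.7 against about 9.8) leaves first, its ortho neighbour follows by O→O acetyl migration with neighbouring-OH assistance, any stray lactate-ring phenol is re-acetylated by the still-activated caffeoyl acetates (transacylation is downhill in that direction), and the alkyl, allyl and cinnamoyl esters and the stereocentres are inert to morpholine at 0 °C.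

**Step 3 (key step)**
Reactants: 6, tethered bis-rosmarinate tetraacetate
Product: 7, 15-membered macrocyclic (1R,2S)-1-(3,4-dihydroxyphenyl)-6,7-dihydroxy-1,2-dihydronaphthalene-2,3-dicarboxylate, whose two (R)-3-(3,4-diacetoxyphenyl)lactate ester arms remain bridged by the 2-methylidenepropane-1,3-diyl tether; expected 30–35% of the pure major isomer, with 6 recovered
Conditions: RVC(+)|Pt(−), divided cell, about +0.8 V vs Ag/AgCl (first wave, set from CV), 1.9 F mol⁻¹; 6 (2 mM), 2,6-lutidine (3 equiv), Bu4NPF6 (0.1 M), HFIP–CH2Cl2 (1:1), 0 °C, Ar; then TFA (5 equiv), 23 °C, 1 h; aq. Na2S2O4 work-up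
Reagents that add atoms: none (net loss of 2 H⁺ and 2 e⁻)
Why: Proposed new method: tether-templated anodic 8–8′ dehydrodimerisation/cyclisation – at this potential only the two free caffeoyl catechols are electroactive (aryl diacetates, esters and the 1,1-disubstituted alkene oxidise more than 1 V higher), about 2 F mol⁻¹ leaves on average one o-quinone arm and one catechol arm in the same molecule, these comproportionate to a geminate bis-semiquinone whose C8 spin density collapses to the C8–C8′ bond (15-membered ring, whereas the 8–O–4′ and 8–5′ modes would need rings of 20 or more members bridged through the arene, and oligomerisation and product over-oxidation to the arylnaphthalene are starved by 2 mM dilution and the charge limit), one 2-hydroxy-p-quinone methide then tautomerises back to the cinnamate and its C6 (para to the 3-OH) adds to C7′ of the other quinone methide, with the acid chase funnelling any doubly tautomerised dibenzylidenesuccinate into the same ring closure; stereocontrol: with Z-esters and each Cα–H eclipsing its acyl C=O, the two bought (R) centres hold both tether carboxyls inside and both diacetoxybenzyl groups outside the forming ring, with the quinone-methide arms anti, best when the Re faces of C8 and C8′ meet, giving the C2-symmetric (8S,8′S) bis-quinone methide (so either tautomerisation leaves C2 = S), and ring closure anti to the C2 ester (pseudo-diaxial trans, the relative configuration normally obtained for this lignan class) sets C1 = R (predicted dr about 4:1 from this qualitative model, sense to be confirmed against natural material, minor (1S,2R) isomer removed by chromatography); the closest known reaction types are the MnO2/Mn(OAc)3/FeCl3 oxidative 8–8′ coupling of caffeate and sinapate esters to trans-1-aryl-1,2-dihydronaphthalenes, anodic phenol coupling in HFIP and tether-directed oxidative coupling of galloyl esters, none of them shown electrochemically, intramolecularly or diastereoselectively on a rosmarinate.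

**Step 4**
Reactants: 7, macrocyclic tetraacetate
Product: 8, rabdosiin; expected about 70%
Conditions: Pd(PPh3)4 (5 mol %), pyrrolidine (30 equiv), degassed THF–MeOH (4:1), 0 → 23 °C, 3 h, Ar; 1 M HCl to pH 2; C18 then Sephadex LH-20
Reagents that add atoms: none
Why: In this Tsuji–Trost deallylation both C–O bonds of the 2-methylidenepropane-1,3-diyl diester ionise in turn to π-allyl-Pd species with two equivalent CH2 termini that pyrrolidine traps (no regiochemical dead end), the same excess amine aminolyses the four remaining aryl acetates, and the C2/C3 alkyl esters, the C3=C4 bond and all four stereocentres are untouched (trans C1/C2 is also the thermodynamic arrangement).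

## Compound list

1 | (R)-rosmarinic acid | O=C(/C=C/c1ccc(O)c(O)c1)O[C@H](Cc1ccc(O)c(O)c1)C(=O)O | starting material
2 | 3-chloro-2-(chloromethyl)prop-1-ene | C=C(CCl)CCl | starting material
3 | 2-methylidenepropane-1,3-diyl bis[(R)-rosmarinate] (octaphenol, not isolated) | C=C(COC(=O)[C@@H](Cc1ccc(O)c(O)c1)OC(=O)/C=C/c1ccc(O)c(O)c1)COC(=O)[C@@H](Cc1ccc(O)c(O)c1)OC(=O)/C=C/c1ccc(O)c(O)c1 | intermediate
4 | acetic anhydride | CC(=O)OC(C)=O | starting material
5 | octaacetate of 3 | C=C(COC(=O)[C@@H](Cc1ccc(OC(C)=O)c(OC(C)=O)c1)OC(=O)/C=C/c1ccc(OC(C)=O)c(OC(C)=O)c1)COC(=O)[C@@H](Cc1ccc(OC(C)=O)c(OC(C)=O)c1)OC(=O)/C=C/c1ccc(OC(C)=O)c(OC(C)=O)c1 | intermediate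
6 | tethered bis-rosmarinate, lactate-ring tetraacetate, caffeoyl catechols free | C=C(COC(=O)[C@@H](Cc1ccc(OC(C)=O)c(OC(C)=O)c1)OC(=O)/C=C/c1ccc(O)c(O)c1)COC(=O)[C@@H](Cc1ccc(OC(C)=O)c(OC(C)=O)c1)OC(=O)/C=C/c1ccc(O)c(O)c1 | intermediate
7 | 15-membered macrocyclic (1R,2S)-rabdosiin 2-methylidenepropane-1,3-diyl diester, lactate-ring tetraacetate | O=C(O[C@H](Cc1ccc(OC(C)=O)c(OC(C)=O)c1)C(=O)OCC(=C)C3)C1=Cc2cc(O)c(O)cc2[C@@H](c2ccc(O)c(O)c2)[C@@H]1C(=O)O[C@H](Cc1ccc(OC(C)=O)c(OC(C)=O)c1)C(=O)O3 | intermediate
8 | rabdosiin | O=C(O[C@H](Cc1ccc(O)c(O)c1)C(=O)O)C1=Cc2cc(O)c(O)cc2[C@@H](c2ccc(O)c(O)c2)[C@@H]1C(=O)O[C@H](Cc1ccc(O)c(O)c1)C(=O)O | target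

## Step count and risks

Total steps: 4 (Step 1 is a one-pot, two-stage operation). Longest linear sequence: 4.

**1. Step 3, the proposed new step**
- Risks: a wrong coupling mode or quinone-derived oligomers, over-oxidation of the more electron-rich product to the arylnaphthalene or benzoxanthene, and a low or reversed diastereomer ratio.
- Fallback (known chemistry): make C8–C8′ by condensation instead of oxidation.
  - A double Stobbe condensation of dimethyl succinate with 3,4-bis(allyloxy)benzaldehyde, then saponification, gives (E,E)-2,3-bis(arylmethylidene)succinic acid.
  - Esterify it (EDC/DMAP) with allyl (R)-3-[3,4-bis(allyloxy)phenyl]lactate, made from commercial sodium (R)-danshensu with allyl bromide/K2CO3.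
  - Run the known 6π photocyclisation/[1,5]-H shift of the dibenzylidenesuccinate at about 350 nm, which gives the cis product. Catalytic DBU then converts it to the trans isomer.
  - Separate the two diastereomers, which the (R)-lactate esters make distinguishable, and finish with Pd(0) global deallylation.

**2. Step 2, selective fourfold deacetylation**
- Risk: insufficient discrimination between caffeoyl and lactate-ring acetates, giving statistical mixtures.
- Fallback: build the differentiated substrate from the other end, so that no selection is needed.
  - Alkylate sodium (R)-danshensu with 2 to give the tethered bis-lactate.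
  - Protect its catechols as acetonides (2,2-dimethoxypropane, TsOH).
  - Acylate the two secondary OH groups with Meldrum's acid to the malonate half-esters.
  - A Knoevenagel–Doebner condensation with 3,4-dihydroxybenzaldehyde then gives the free-catechol caffeate arms.
  - The acetonides come off with aqueous TFA after the tether.

**3. Step 4, one-pot global release**
- Risks: amine-promoted autoxidation of the octaphenol, aromatisation or 1,4-dihydro isomerisation, and incomplete acetate removal.
- Fallback: decouple the two deprotections so that no free amine meets the product.
  - Pd(PPh3)4/PhSiH3 (neutral hydride transfer, the tether leaves as isobutene) gives the diacid tetraacetate.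
  - The aryl acetates are then removed with NH4OAc in aqueous MeOH at near-neutral pH. This costs one extra step.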